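**Plan**
- The first cut is the CH2–CH2 bond between C5 and C6 of the tricosyl chain (counted from the ring). It leads back to two carboxylic acids, nonadecanoic acid and 6-[2-(methoxycarbonyl)-1H-pyrrol-3-yl]hexanoic acid, each activated as its N-hydroxyphthalimide ester.
- The second cut is the pyrrole C3–CH2 bond. It leads back to methyl 3-bromo-1H-pyrrole-2-carboxylate and a 6-zinciohexanoate.
- Enabling feature: the bond lies between two plain CH2 carbons of an unbranched chain, so each can arise as a primary alkyl radical from a CO2H group. The 1H-pyrrole ring carries the C2 CO2Me group and is electron-poor, so it should survive a cathodic nickel cycle, whereas an anodic Kolbe electrolysis would risk oxidising the ring.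
- Forward order: the pyrrole ring is bought, N-Boc protected, given its C6 acid side chain by Negishi coupling and unmasked by one acidolysis. Both acids are converted to redox-active esters, and the chain is completed last by Ni-electrocatalytic doubly decarboxylative coupling.
- Stereochemistry: none is needed, because the target has no stereocentre and no stereogenic double bond.

Key step: step 6

Assumption: the target is achiral, so the request for a single enantiomer is read as a request for the constitution shown.

**Step 1**
Reactants: 1 methyl 3-bromo-1H-pyrrole-2-carboxylate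
Product: 2 1-tert-butyl 2-methyl 3-bromo-1H-pyrrole-1,2-dicarboxylate
Conditions: Boc2O (1.2 equiv), DMAP (0.1 equiv), MeCN, rt
Reagents that add atoms: di-tert-butyl dicarbonate, CC(C)(C)OC(=O)OC(=O)OC(C)(C)C
Why: DMAP-catalysed N-tert-butoxycarbonylation of the acidic pyrrole N–H should be clean; it removes the proton that would quench the alkylzinc in step 2 and favour protodebromination, and it makes the C3–Br bond more electron-poor for oxidative addition.

**Step 2**
Reactants: 2 1-tert-butyl 2-methyl 3-bromo-1H-pyrrole-1,2-dicarboxylate; 3 tert-butyl 6-bromohexanoate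
Product: 5 1-tert-butyl 2-methyl 3-(6-tert-butoxy-6-oxohexyl)-1H-pyrrole-1,2-dicarboxylate, via alkylzinc bromide 4 (not isolated)
Conditions: 3 (1.5 equiv), Zn dust (activated with BrCH2CH2Br/TMSCl), LiCl, THF, 50 °C; then 2, Pd(OAc)2 (2 mol %), SPhos (4 mol %), THF, rt to 40 °C
Reagents that add atoms: none
Why: LiCl-assisted zinc insertion into the primary bromide followed by Negishi sp2–sp3 coupling should work because the alkylzinc tolerates both esters and the carbamate, and the bulky biarylphosphine favours oxidative addition at the ester-flanked C3–Br and reductive elimination over β-hydride elimination.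

**Step 3**
Reactants: 5 1-tert-butyl 2-methyl 3-(6-tert-butoxy-6-oxohexyl)-1H-pyrrole-1,2-dicarboxylate
Product: 6 6-[2-(methoxycarbonyl)-1H-pyrrol-3-yl]hexanoic acid
Conditions: TFA/CH2Cl2 (1:3), 0 °C to rt
Reagents that add atoms: none
Why: Acidolysis by O-alkyl cleavage should remove the tert-butyl ester and the N-Boc group in one operation while the methyl ester stays, and the C2 ester deactivates the pyrrole towards the tert-butyl cation.

**Step 4**
Reactants: 6 6-[2-(methoxycarbonyl)-1H-pyrrol-3-yl]hexanoic acid
Product: 7 1,3-dioxoisoindolin-2-yl 6-[2-(methoxycarbonyl)-1H-pyrrol-3-yl]hexanoate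
Conditions: N-hydroxyphthalimide (1.1 equiv), DIC (1.1 equiv), DMAP (0.1 equiv), CH2Cl2, rt
Reagents that add atoms: N-hydroxyphthalimide, O=C1c2ccccc2C(=O)N1O
Why: Steglich-type carbodiimide esterification should give the redox-active ester, since the non-basic pyrrole N–H is not acylated under these neutral conditions.

**Step 5**
Reactants: 8 nonadecanoic acid
Product: 9 1,3-dioxoisoindolin-2-yl nonadecanoate
Conditions: N-hydroxyphthalimide (1.1 equiv), DIC (1.1 equiv), DMAP (0.1 equiv), CH2Cl2, rt
Reagents that add atoms: N-hydroxyphthalimide, O=C1c2ccccc2C(=O)N1O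
Why: The same Steglich-type carbodiimide esterification applied to an unfunctionalised fatty acid should give the second redox-active ester.

**Step 6**
Reactants: 7 1,3-dioxoisoindolin-2-yl 6-[2-(methoxycarbonyl)-1H-pyrrol-3-yl]hexanoate; 9 1,3-dioxoisoindolin-2-yl nonadecanoate (3 equiv)
Product: 10 methyl 3-tricosyl-1H-pyrrole-2-carboxylate
Conditions: NiCl2·6H2O (20 mol %), 2,2':6',2''-terpyridine (20 mol %), AgNO3 (0.3 equiv, electrode modifier), NMP/THF, Mg(+)/RVC(−), undivided cell, constant current, rt
Reagents that add atoms: none
Why: At the silver-coated cathode Ni(II)/terpyridine is reduced to low-valent nickel, which passes single electrons to both N-acyloxyphthalimides so that each loses phthalimide anion and CO2 and gives a primary radical (octadecyl from 9, 5-[2-(methoxycarbonyl)pyrrol-3-yl]pentyl from 7); successive capture of the two radicals at nickel gives a dialkylnickel(III) species that forms the CH2–CH2 bond by reductive elimination while the magnesium anode is consumed. The closest known reaction type is the nickel-electrocatalytic doubly decarboxylative C(sp3)–C(sp3) coupling of two primary redox-active esters, a reductive counterpart of the mixed Kolbe electrolysis. No ring is closed and no stereocentre is created. The step needs cross-coupling over homo-coupling, which the threefold excess of the inexpensive ester 9 should secure, the non-polar homo-dimer being easy to separate from the pyrrole ester. It also needs the heterocycle to stay intact: the C2 ester makes the pyrrole electron-poor, the ring is never exposed to an oxidising anode potential, and the only base formed (phthalimide anion) is too weak to deprotonate the pyrrole N–H, so N-acylation by the active esters is not expected.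

**Compound list**
1 | methyl 3-bromo-1H-pyrrole-2-carboxylate | COC(=O)c1[nH]ccc1Br | starting material
2 | 1-tert-butyl 2-methyl 3-bromo-1H-pyrrole-1,2-dicarboxylate | COC(=O)c1c(Br)ccn1C(=O)OC(C)(C)C | intermediate
3 | tert-butyl 6-bromohexanoate | BrCCCCCC(=O)OC(C)(C)C | starting material
4 | (6-tert-butoxy-6-oxohexyl)zinc bromide | Br[Zn]CCCCCC(=O)OC(C)(C)C | intermediate (not isolated)
5 | 1-tert-butyl 2-methyl 3-(6-tert-butoxy-6-oxohexyl)-1H-pyrrole-1,2-dicarboxylate | COC(=O)c1c(CCCCCC(=O)OC(C)(C)C)ccn1C(=O)OC(C)(C)C | intermediate
6 | 6-[2-(methoxycarbonyl)-1H-pyrrol-3-yl]hexanoic acid | COC(=O)c1[nH]ccc1CCCCCC(=O)O | intermediate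
7 | 1,3-dioxoisoindolin-2-yl 6-[2-(methoxycarbonyl)-1H-pyrrol-3-yl]hexanoate | COC(=O)c1[nH]ccc1CCCCCC(=O)ON1C(=O)c2ccccc2C1=O | intermediate
8 | nonadecanoic acid | CCCCCCCCCCCCCCCCCCC(=O)O | starting material
9 | 1,3-dioxoisoindolin-2-yl nonadecanoate | CCCCCCCCCCCCCCCCCCC(=O)ON1C(=O)c2ccccc2C1=O | intermediate
10 | methyl 3-tricosyl-1H-pyrrole-2-carboxylate | CCCCCCCCCCCCCCCCCCCCCCCc1cc[nH]c1C(=O)OC | target

**Step count**
Total: 6 steps. Longest linear sequence: 5 steps (steps 1, 2, 3, 4 and 6).

**Steps most likely to fail**

Step 6. The two radicals may couple statistically with themselves, may be reduced to the alkanes before they meet at nickel, or the long-chain ester may dissolve poorly in the cell solvent. The fallback sets out from 7 and comes back at 10 by a polarity-differentiated, non-electrochemical coupling. Commercial octadecylmagnesium chloride is transmetalated with ZnCl2 (0.5 equiv) in THF to dioctadecylzinc F1. This is used in excess, so that the N–H is covered, in a nickel-catalysed decarboxylative alkyl–alkyl Negishi coupling with 7 (NiCl2·glyme, 4,4'-di-tert-butyl-2,2'-bipyridine, THF/DMF, rt). The same bond is formed, but the octadecyl partner is a preformed nucleophile, so homo-coupling of the pyrrole fragment is no longer statistical.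

Step 2. Oxidative addition at the electron-rich C3–Br bond may be slow, so that protonolysis of the alkylzinc, protodebromination or β-hydride elimination of the alkylpalladium intermediate takes over. The fallback sets out from 2 and comes back at 5 without an sp3 organometallic. Sonogashira coupling of 2 with commercial tert-butyl hex-5-ynoate (Pd(PPh3)2Cl2, CuI, Et3N, DMF, 60 °C) should give 1-tert-butyl 2-methyl 3-(6-tert-butoxy-6-oxohex-1-yn-1-yl)-1H-pyrrole-1,2-dicarboxylate F2. Hydrogenation of the triple bond (H2, Pd/C, EtOAc) then gives 5.

Step 3. The tert-butyl cation may be recaptured by the α-free pyrrole ring (C-alkylation), the N-carbamate may cleave sluggishly, or the pyrrole may oligomerise in strong acid. The fallback sets out from 2 and comes back at 6 with an orthogonal, acid-free pair of protecting groups. Commercial benzyl 6-bromohexanoate is converted with Zn/LiCl in THF into [6-(benzyloxy)-6-oxohexyl]zinc bromide F3. Negishi coupling with 2 under the conditions of step 2 gives 1-tert-butyl 2-methyl 3-[6-(benzyloxy)-6-oxohexyl]-1H-pyrrole-1,2-dicarboxylate F4. Hydrogenolysis (H2, Pd/C, EtOAc) gives 6-[1-(tert-butoxycarbonyl)-2-(methoxycarbonyl)-1H-pyrrol-3-yl]hexanoic acid F5. Thermolysis of the N-Boc group (hexafluoroisopropanol, sealed tube, about 120 °C) then gives 6.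

**Further compounds**
F1 | step 6 | dioctadecylzinc | CCCCCCCCCCCCCCCCCC[Zn]CCCCCCCCCCCCCCCCCC
F2 | step 2 | 1-tert-butyl 2-methyl 3-(6-tert-butoxy-6-oxohex-1-yn-1-yl)-1H-pyrrole-1,2-dicarboxylate | COC(=O)c1c(C#CCCCC(=O)OC(C)(C)C)ccn1C(=O)OC(C)(C)C
F3 | step 3 | [6-(benzyloxy)-6-oxohexyl]zinc bromide | Br[Zn]CCCCCC(=O)OCc1ccccc1
F4 | step 3 | 1-tert-butyl 2-methyl 3-[6-(benzyloxy)-6-oxohexyl]-1H-pyrrole-1,2-dicarboxylate | COC(=O)c1c(CCCCCC(=O)OCc2ccccc2)ccn1C(=O)OC(C)(C)C
F5 | step 3 | 6-[1-(tert-butoxycarbonyl)-2-(methoxycarbonyl)-1H-pyrrol-3-yl]hexanoic acid | COC(=O)c1c(CCCCCC(=O)O)ccn1C(=O)OC(C)(C)C
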